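**Plan**

1. Cuts: the C15 aldehyde and the C11=C13 methylene go back to a silyl ether and a phosphonate. The lactone is then opened at C7–C11 to an O8 diazo(phosphoryl)acetate. Behind it the three ester C–O bonds, the C8–O bond (to a C7=C8 enone), the C5–C4 bond (enol triflate plus alkenylzinc) and the C10 vinyl group (from allyl) are cut, ending at 2-methylcyclohexane-1,3-dione.
2. Forward: the cyclohexane is present from the start. C10 is allylated and the dione desymmetrised, allyl is trimmed to vinyl, the carbonyl is moved from C5 to C6 while the C4 unit is coupled to C5, O8 is delivered from O9, C6 is reduced and acylated, and the γ-lactone, the only ring made, closes last.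
3. Enabling feature: in the cyclohexane C5–C10 the lactone carbon C11 sits on C7, next to C8 whose oxygen is equatorial. Before lactonisation C7 is an unbranched CH2, so a carbenoid held on an O8 ester reaches its equatorial hydrogen through a five-membered transition ring, while the C9 hydrogen is deactivated by its geminal acetoxy group.
4. Stereochemistry: C9 and C10 from a catalyst-controlled reduction; C8 from oxygen delivery tethered to O9 (cis); C5 by equilibration next to the C6 ketone; C6 by hydride attack anti to the axial C10 methyl; C7 by retention in the C–H insertion.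

Key step: step 19

Convention: target atoms are numbered C1–C15 (ring C5–C10, vinyl C1=C2, methyl C14, side chain C4(=C3)–C15, lactone C11(=C13)–C12); β is the ring face of the C10 methyl group, α the opposite face.

Assumption: in step 2 the quaternary carbon is taken to act as the large group in the oxazaborolidine transition state, as for tert-alkyl ketones; if the opposite ketol enantiomer forms, the (R)-catalyst is used instead.

**Route**

Step 1
Reactants: 1 2-methylcyclohexane-1,3-dione
Product: 2 2-allyl-2-methylcyclohexane-1,3-dione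
Conditions: allyl acetate, Pd(PPh3)4 (2 mol %), DBU, THF, rt
Reagents that add atoms: allyl acetate, C=CCOC(C)=O
Why: Tsuji–Trost allylation: the stabilised dione enolate attacks the π-allylpalladium complex at carbon, which should give the quaternary C10 without O-allylation.

Step 2
Reactants: 2 2-allyl-2-methylcyclohexane-1,3-dione
Product: 3 (2R,3R)-2-allyl-3-hydroxy-2-methylcyclohexan-1-one
Conditions: (S)-2-methyl-CBS-oxazaborolidine (20 mol %), catecholborane, toluene, −78 °C; aqueous work-up
Reagents that add atoms: none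
Why: Corey–Bakshi–Shibata reduction of one of the two enantiotopic carbonyl groups, with the quaternary carbon as the large substituent and hydride arriving on the methyl-bearing face, should give the 3R alcohol cis to the allyl group and thereby fix both C9 and C10.

Step 3
Reactants: 3 (2R,3R)-2-allyl-3-hydroxy-2-methylcyclohexan-1-one
Product: 4 (2R,3R)-2-allyl-2-methyl-3-(triethylsilyloxy)cyclohexan-1-one
Conditions: Et3SiCl, imidazole, DMF, 0 °C to rt
Reagents that add atoms: chlorotriethylsilane, CC[Si](Cl)(CC)CC
Why: Silylation of the secondary alcohol, which blocks retro-aldol opening and alkoxide-driven side reactions in the enolate steps that follow.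

Step 4
Reactants: 4 (2R,3R)-2-allyl-2-methyl-3-(triethylsilyloxy)cyclohexan-1-one
Product: 5 (2R,3R)-2-methyl-2-[(E)-prop-1-enyl]-3-(triethylsilyloxy)cyclohexan-1-one
Conditions: RuHCl(CO)(PPh3)3 (5 mol %), toluene, 80 °C
Reagents that add atoms: none
Why: Ruthenium hydride-catalysed alkene isomerisation by hydrometalation and β-hydride elimination moves the double bond one position inwards and cannot go further because C10 is quaternary.

Step 5
Reactants: 5 (2R,3R)-2-methyl-2-[(E)-prop-1-enyl]-3-(triethylsilyloxy)cyclohexan-1-one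
Product: 6 (2R,3R)-2-methyl-3-(triethylsilyloxy)-2-vinylcyclohexan-1-one
Conditions: second-generation Hoveyda–Grubbs catalyst (5 mol %), ethylene (1 atm), toluene, 40 °C
Reagents that add atoms: ethylene, C=C
Why: Cross-metathesis with ethylene (ethenolysis) exchanges the ethylidene end for a methylene, the ruthenium carbene staying on the unhindered carbon so that the neopentyl position only receives CH2.

Step 6
Reactants: 6 (2R,3R)-2-methyl-3-(triethylsilyloxy)-2-vinylcyclohexan-1-one
Product: 8 (5R,6R)-6-methyl-5-(triethylsilyloxy)-6-vinylcyclohex-2-en-1-one, via trimethylsilyl enol ether 7 (not isolated)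
Conditions: LiN(i-Pr)2, Me3SiCl, THF, −78 °C; solvent exchange; Pd(OAc)2 (1.05 equiv), MeCN, rt
Reagents that add atoms: none
Why: Saegusa–Ito dehydrogenation: the ketone can enolise only towards C6, so the silyl enol ether and the enone (C5 ketone, C6=C7) should form as single regioisomers.

Step 7
Reactants: 8 (5R,6R)-6-methyl-5-(triethylsilyloxy)-6-vinylcyclohex-2-en-1-one
Product: 9 C6-hydroxy β,γ-enone (C5 ketone; C6–OH as epimers; C7=C8; C9α–OSiEt3)
Conditions: KN(SiMe3)2, THF, −78 °C; 2-(phenylsulfonyl)-3-phenyloxaziridine; H2O quench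
Reagents that add atoms: 2-(phenylsulfonyl)-3-phenyloxaziridine, O=S(=O)(N1OC1c1ccccc1)c1ccccc1
Why: With no α′ hydrogen the base removes a C8 hydrogen, and the extended enolate is oxidised at its α carbon C6 by the N-sulfonyloxaziridine (Davis hydroxylation); the C6 configuration is irrelevant because C6 becomes trigonal in step 9.

Step 8
Reactants: 9 C6-hydroxy β,γ-enone
Product: 10 C6,C9-bis(triethylsilyloxy) β,γ-enone
Conditions: Et3SiCl, imidazole, DMF, 0 °C
Reagents that add atoms: chlorotriethylsilane, CC[Si](Cl)(CC)CC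
Why: Silylation of the secondary α-hydroxy ketone so that the C6 oxygen survives as a silyl enol ether through steps 9 and 11.

Step 9
Reactants: 10 C6,C9-bis(triethylsilyloxy) β,γ-enone
Product: 11 dienyl triflate (C5–OSO2CF3; C5=C6–OSiEt3; C7=C8; C9α–OSiEt3)
Conditions: KN(SiMe3)2, THF, −78 °C; PhNTf2
Reagents that add atoms: N-phenylbis(trifluoromethanesulfonimide), O=S(=O)(N(c1ccccc1)S(=O)(=O)C(F)(F)F)C(F)(F)F
Why: Enol triflate formation: the C6 hydrogen, α to the ketone and allylic, is the only one that can be removed, and the potassium dienolate is sulfonylated on oxygen.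

Step 10
Reactants: 12 2-bromoprop-2-en-1-ol
Product: 13 (2-bromoallyloxy)(tert-butyl)diphenylsilane
Conditions: t-BuPh2SiCl, imidazole, CH2Cl2, rt
Reagents that add atoms: tert-butyl(chloro)diphenylsilane, CC(C)(C)[Si](Cl)(c1ccccc1)c1ccccc1
Why: Silylation of the primary alcohol with a silyl group that outlasts the acid and fluoride steps up to step 21.

Step 11
Reactants: 11 dienyl triflate; 13 (2-bromoallyloxy)(tert-butyl)diphenylsilane
Product: 17 γ-hydroxy enone (C6 ketone; C7=C8; C9α–OH; C5 side chain C4(=C3H2)–C15H2–OSi(t-Bu)Ph2; C5 epimers), via 2-lithioallyl silyl ether 14 (not isolated), via alkenylzinc bromide 15 (not isolated), via silyl dienol ether 16 (not isolated)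
Conditions: 13, t-BuLi (2 equiv), Et2O, −78 °C; ZnBr2, THF, −78 to 0 °C; 11, Pd(PPh3)4 (5 mol %), THF, 50 °C; then HF·pyridine, pyridine, THF, 0 °C
Reagents that add atoms: none
Why: Bromine–lithium exchange and transmetalation give an alkenylzinc that undergoes Negishi coupling with the enol triflate to form C5–C4, after which fluoride cleaves the silyl dienol ether and the C9 triethylsilyl ether (the tert-butyldiphenylsilyl ether is slower) and the dienol is protonated at C5 to the β,γ-unsaturated ketone, C5 being left uncontrolled at this stage.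

Step 12
Reactants: 17 γ-hydroxy enone
Product: 19 acetal ketone (C6 ketone; cis-fused O8/O9 cyclohexylmethylene acetal on the α face; C5β side chain), via hemiacetal 18 (not isolated)
Conditions: cyclohexanecarbaldehyde (2 equiv), 1-[3,5-bis(trifluoromethyl)phenyl]-3-[2-(dimethylamino)ethyl]thiourea (10 mol %), CH2Cl2, rt; then DBU (20 mol %), rt
Reagents that add atoms: cyclohexanecarbaldehyde, O=CC1CCCCC1
Why: Hemiacetal formation at O9 and intramolecular oxa-Michael addition (exo closure of a 1,3-dioxolane) under amine–thiourea catalysis bring O8 to C8 on the face of O9, so C8 is set cis to C9 by the ring fusion, and the amidine then equilibrates C5 next to the ketone to the β epimer, whose side chain is equatorial whereas the α epimer would be 1,3-diaxial to O9 or need an axial vinyl group.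

Step 13
Reactants: 19 acetal ketone
Product: 20 C6β alcohol (axial hydroxyl)
Conditions: LiBH(s-Bu)3, THF, −78 °C; aqueous work-up
Reagents that add atoms: none
Why: Ketone reduction with a bulky trialkylborohydride: the axial C10 methyl closes the β face, so hydride should arrive equatorially from the α face and give the axial 6β alcohol.

Step 14
Reactants: 20 C6β alcohol; 21 angelic acid ((Z)-2-methylbut-2-enoic acid)
Product: 23 C6β angelate of 20, via mixed anhydride 22 (not isolated)
Conditions: 21, 2,4,6-trichlorobenzoyl chloride, Et3N, toluene, rt; then 20, toluene, 80 °C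
Reagents that add atoms: none
Why: Yamaguchi esterification through the mixed anhydride, run without a nucleophilic catalyst, should acylate the hindered axial alcohol at the less hindered angeloyl carbonyl without isomerisation of the Z alkene to the tiglate.

Step 15
Reactants: 23 C6β angelate acetal
Product: 24 C8α,C9α-diol C6β-angelate
Conditions: AcOH/H2O (4:1), 60 °C
Reagents that add atoms: none
Why: Acid-catalysed acetal hydrolysis under conditions that the esters, the alkenes and the tert-butyldiphenylsilyl ether tolerate.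

Step 16
Reactants: 24 C8α,C9α-diol C6β-angelate; 25 (diethoxyphosphoryl)acetic acid
Product: 26 C8 (diethoxyphosphoryl)acetate (C9 hydroxyl free)
Conditions: 25, DCC, DMAP (10 mol %), CH2Cl2, 0 °C
Reagents that add atoms: none
Why: Steglich esterification, selective for the equatorial C8 hydroxyl over the axial C9 hydroxyl that is flanked by the quaternary C10.

Step 17
Reactants: 26 C8 (diethoxyphosphoryl)acetate
Product: 27 C9 acetate C8 (diethoxyphosphoryl)acetate
Conditions: Ac2O, pyridine, DMAP (cat.), CH2Cl2, rt
Reagents that add atoms: acetic anhydride, CC(=O)OC(C)=O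
Why: Acetylation of the remaining hindered secondary alcohol under 4-(dimethylamino)pyridine catalysis, the C8 ester staying in its favoured equatorial position.

Step 18
Reactants: 27 C9 acetate C8 (diethoxyphosphoryl)acetate
Product: 28 C8 diazo(diethoxyphosphoryl)acetate (insertion precursor; C7 is CH2)
Conditions: 4-acetamidobenzenesulfonyl azide, DBU, MeCN, 0 °C to rt
Reagents that add atoms: 4-acetamidobenzenesulfonyl azide, CC(=O)Nc1ccc(cc1)S(=O)(=O)N=[N+]=[N-]
Why: Regitz diazo transfer to the doubly activated methylene of the phosphonoacetate.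

Step 19
Reactants: 28 C8 diazo(diethoxyphosphoryl)acetate
Product: 29 trans-fused α-(diethoxyphosphoryl) γ-lactone (C7–C11 bond on the β face; C11 epimers equivalent)
Conditions: Rh2(O2CC7H15)4 (2 mol %), CH2Cl2, 40 °C, slow addition of 28
Reagents that add atoms: none
Why: Divalent rhodium decomposes the diazo ester to an electrophilic carbenoid that inserts into the C7–H bond in a concerted three-centre process with retention, forming C7–C11. The closest known reaction is the dirhodium-catalysed 1,5 C–H insertion of α-diazo-α-phosphonoacetates of cyclohexanols to α-phosphono γ-lactones. The lactone closes by 1,5-insertion through a five-membered transition ring in which O8 and C7 are already ring neighbours, giving the trans-fused bicycle. C7 is set by insertion into the equatorial (β) hydrogen, which the equatorial O8 on the chair fixed by the axial C10 methyl and the equatorial C5 side chain presents to the carbenoid; C11 should form mainly with phosphorus trans to C6 and is removed in step 20. The step needs C7–H to win over C9–H, over the carbinol C8–H and over the alkenes: C9–H is tertiary, next to the quaternary C10 and deactivated by its geminal acetoxy group, four-membered closure at C8 is disfavoured, the axial C7–H is antiperiplanar to the C6–O bond and so more deactivated than the equatorial one, and the C1=C2 and C3=C4 double bonds are out of reach of the O8 tether while the angelate alkene is electron-poor.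

Step 20
Reactants: 29 trans-fused α-(diethoxyphosphoryl) γ-lactone
Product: 30 α-methylene γ-lactone C15 silyl ether
Conditions: aqueous HCHO, K2CO3, THF, 0 °C to rt
Reagents that add atoms: formaldehyde, C=O
Why: Horner–Wadsworth–Emmons olefination of the acidic α-phosphono lactone with formaldehyde under carbonate base, which spares the acetate and angelate; both C11 epimers give the same exocyclic alkene.

Step 21
Reactants: 30 α-methylene γ-lactone C15 silyl ether
Product: 31 C15 allylic alcohol
Conditions: HF·pyridine, pyridine, THF, 0 °C to rt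
Reagents that add atoms: none
Why: Fluoride-mediated cleavage of the primary silyl ether under pyridine-buffered conditions that leave the three esters and the methylene lactone untouched.

Step 22
Reactants: 31 C15 allylic alcohol
Product: 32 CNP0228039.1 (target)
Conditions: Dess–Martin periodinane, CH2Cl2, rt
Reagents that add atoms: none
Why: Dess–Martin oxidation of the primary allylic alcohol to the aldehyde without touching the other alkenes or esters.

**Compound list**

1 | 2-methylcyclohexane-1,3-dione | CC1C(=O)CCCC1=O | starting material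
2 | 2-allyl-2-methylcyclohexane-1,3-dione | C=CCC1(C)C(=O)CCCC1=O | intermediate
3 | (2R,3R)-2-allyl-3-hydroxy-2-methylcyclohexan-1-one | C=CC[C@]1(C)[C@H](O)CCCC1=O | intermediate
4 | (2R,3R)-2-allyl-2-methyl-3-(triethylsilyloxy)cyclohexan-1-one | C=CC[C@]1(C)[C@H](O[Si](CC)(CC)CC)CCCC1=O | intermediate
5 | (2R,3R)-2-methyl-2-[(E)-prop-1-enyl]-3-(triethylsilyloxy)cyclohexan-1-one | C/C=C/[C@]1(C)[C@H](O[Si](CC)(CC)CC)CCCC1=O | intermediate
6 | (2R,3R)-2-methyl-3-(triethylsilyloxy)-2-vinylcyclohexan-1-one | C=C[C@]1(C)[C@H](O[Si](CC)(CC)CC)CCCC1=O | intermediate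
7 | trimethylsilyl enol ether of 6 (C5–OSiMe3, C5=C6) | C=C[C@]1(C)[C@H](O[Si](CC)(CC)CC)CCC=C1O[Si](C)(C)C | intermediate
8 | (5R,6R)-6-methyl-5-(triethylsilyloxy)-6-vinylcyclohex-2-en-1-one (C5 ketone, C6=C7) | C=C[C@]1(C)[C@H](O[Si](CC)(CC)CC)CC=CC1=O | intermediate
9 | C6-hydroxy β,γ-enone (C5 ketone, C6–OH epimers, C7=C8, C9α–OSiEt3, C10 β-methyl α-vinyl) | C=C[C@]1(C)[C@H](O[Si](CC)(CC)CC)C=CC(O)C1=O | intermediate
10 | C6,C9-bis(triethylsilyloxy) β,γ-enone | C=C[C@]1(C)[C@H](O[Si](CC)(CC)CC)C=CC(O[Si](CC)(CC)CC)C1=O | intermediate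
11 | dienyl triflate (C5–OTf, C5=C6–OSiEt3, C7=C8, C9α–OSiEt3) | C=C[C@]1(C)[C@H](O[Si](CC)(CC)CC)C=CC(O[Si](CC)(CC)CC)=C1OS(=O)(=O)C(F)(F)F | intermediate
12 | 2-bromoprop-2-en-1-ol | OCC(Br)=C | starting material
13 | (2-bromoallyloxy)(tert-butyl)diphenylsilane | C=C(Br)CO[Si](c1ccccc1)(c1ccccc1)C(C)(C)C | intermediate
14 | [3-(tert-butyldiphenylsilyloxy)prop-1-en-2-yl]lithium | [Li]C(=C)CO[Si](c1ccccc1)(c1ccccc1)C(C)(C)C | intermediate
15 | [3-(tert-butyldiphenylsilyloxy)prop-1-en-2-yl]zinc bromide | Br[Zn]C(=C)CO[Si](c1ccccc1)(c1ccccc1)C(C)(C)C | intermediate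
16 | silyl dienol ether (C5 bearing the C4 unit, C5=C6–OSiEt3, C7=C8, C9α–OSiEt3) | C=C[C@]1(C)[C@H](O[Si](CC)(CC)CC)C=CC(O[Si](CC)(CC)CC)=C1C(=C)CO[Si](c1ccccc1)(c1ccccc1)C(C)(C)C | intermediate
17 | γ-hydroxy enone (C6 ketone, C7=C8, C9α–OH, C5 side chain, C5 epimers) | C=C[C@]1(C)[C@H](O)C=CC(=O)C1C(=C)CO[Si](c1ccccc1)(c1ccccc1)C(C)(C)C | intermediate
18 | C9 hemiacetal of 17 with cyclohexanecarbaldehyde | C=C[C@]1(C)[C@H](OC(O)C2CCCCC2)C=CC(=O)C1C(=C)CO[Si](c1ccccc1)(c1ccccc1)C(C)(C)C | intermediate
19 | acetal ketone (C6 ketone, cis-fused O8/O9 cyclohexylmethylene acetal on the α face, C5β side chain; acetal carbon unassigned) | C=C[C@]1(C)[C@@H]2OC(C3CCCCC3)O[C@@H]2CC(=O)[C@H]1C(=C)CO[Si](c1ccccc1)(c1ccccc1)C(C)(C)C | intermediate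
20 | C6β alcohol of 19 | C=C[C@]1(C)[C@@H]2OC(C3CCCCC3)O[C@@H]2C[C@@H](O)[C@H]1C(=C)CO[Si](c1ccccc1)(c1ccccc1)C(C)(C)C | intermediate
21 | angelic acid, (Z)-2-methylbut-2-enoic acid | C/C=C(/C)C(=O)O | starting material
22 | angelic 2,4,6-trichlorobenzoic anhydride | C/C=C(/C)C(=O)OC(=O)c1c(Cl)cc(Cl)cc1Cl | intermediate
23 | C6β angelate acetal | C=C[C@]1(C)[C@@H]2OC(C3CCCCC3)O[C@@H]2C[C@@H](OC(=O)/C(C)=C\C)[C@H]1C(=C)CO[Si](c1ccccc1)(c1ccccc1)C(C)(C)C | intermediate
24 | C8α,C9α-diol C6β-angelate | C=C[C@]1(C)[C@H](O)[C@H](O)C[C@@H](OC(=O)/C(C)=C\C)[C@H]1C(=C)CO[Si](c1ccccc1)(c1ccccc1)C(C)(C)C | intermediate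
25 | (diethoxyphosphoryl)acetic acid | CCOP(=O)(CC(=O)O)OCC | starting material
26 | C8 (diethoxyphosphoryl)acetate, C9 hydroxyl free | C=C[C@]1(C)[C@H](O)[C@H](OC(=O)CP(=O)(OCC)OCC)C[C@@H](OC(=O)/C(C)=C\C)[C@H]1C(=C)CO[Si](c1ccccc1)(c1ccccc1)C(C)(C)C | intermediate
27 | C9 acetate C8 (diethoxyphosphoryl)acetate | C=C[C@]1(C)[C@H](OC(C)=O)[C@H](OC(=O)CP(=O)(OCC)OCC)C[C@@H](OC(=O)/C(C)=C\C)[C@H]1C(=C)CO[Si](c1ccccc1)(c1ccccc1)C(C)(C)C | intermediate
28 | C8 diazo(diethoxyphosphoryl)acetate (insertion precursor) | C=C[C@]1(C)[C@H](OC(C)=O)[C@H](OC(=O)C(=[N+]=[N-])P(=O)(OCC)OCC)C[C@@H](OC(=O)/C(C)=C\C)[C@H]1C(=C)CO[Si](c1ccccc1)(c1ccccc1)C(C)(C)C | intermediate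
29 | trans-fused α-(diethoxyphosphoryl) γ-lactone (C11 shown with phosphorus trans to C6) | C=C[C@]1(C)[C@H](OC(C)=O)[C@@H]2OC(=O)[C@H](P(=O)(OCC)OCC)[C@H]2[C@@H](OC(=O)/C(C)=C\C)[C@H]1C(=C)CO[Si](c1ccccc1)(c1ccccc1)C(C)(C)C | intermediate
30 | α-methylene γ-lactone C15 tert-butyldiphenylsilyl ether | C=C[C@]1(C)[C@H](OC(C)=O)[C@@H]2OC(=O)C(=C)[C@H]2[C@@H](OC(=O)/C(C)=C\C)[C@H]1C(=C)CO[Si](c1ccccc1)(c1ccccc1)C(C)(C)C | intermediate
31 | C15 allylic alcohol | C=C[C@]1(C)[C@H](OC(C)=O)[C@@H]2OC(=O)C(=C)[C@H]2[C@@H](OC(=O)/C(C)=C\C)[C@H]1C(=C)CO | intermediate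
32 | CNP0228039.1 | C=C[C@]1(C)[C@H](OC(C)=O)[C@@H]2OC(=O)C(=C)[C@H]2[C@@H](OC(=O)/C(C)=C\C)[C@H]1C(=C)C=O | target

**Step count and risks**

Total steps: 22. Longest linear sequence: 21 steps (1 to 32 through steps 1–9 and 11–22).

Steps most likely to fail:

1. Step 19. The C7 hydrogens lie next to the acylated C6, so insertion may be slow and the carbenoid may drift into the carbinol C8–H bond (four-membered closure), the tertiary C9–H bond or the C1=C2 alkene. Fallback with a smaller, more electrophilic carbenoid and a different methylenation: the route sets out from 24. Steglich esterification of the C8 hydroxyl with 3-(tert-butoxy)-3-oxopropanoic acid gives the C8 tert-butyl malonate F1. Acetylation as in step 17 gives the C9 acetate F2. Diazo transfer as in step 18 gives the C8 tert-butyl diazomalonate F3. Insertion with Rh2(OAc)4 in CH2Cl2 gives the trans-fused α-(tert-butoxycarbonyl) γ-lactone F4. CF3CO2H in CH2Cl2 removes the tert-butyl group to give the trans-fused α-carboxy γ-lactone F5. Decarboxylative Mannich methylenation (Et2NH, aqueous HCHO, AcOH, NaOAc) then returns the route at 30.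

2. Step 11. Transmetalation or reductive elimination may fail at the tetrasubstituted enol triflate that is flanked by the quaternary C10, so that the triflate is lost by reduction or S–O cleavage instead of coupling. Fallback by carbonyl addition and dehydration: the route sets out from 10. The alkenyllithium 14, made from 13 as in step 11, is added to the C5 carbonyl in THF at −78 °C to give the tertiary C5 alcohol F6. Dehydration with the Burgess reagent, for which C6 offers the only β-hydrogen, returns the route at 16, which is carried on to 17 by the fluoride stage of step 11.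

3. Step 12. The hemiacetal equilibrium at the hindered C9 hydroxyl may be too unfavourable for oxygen delivery to C8, or the adduct may revert to the enone during the C5 equilibration. Fallback by boron-tethered hydroxide delivery: the route sets out from 17. PhB(OH)2 and a tertiary amine (molecular sieves, CH2Cl2) give the cyclic O8,O9 phenylboronate ketone F7 with the new C8–O bond cis to O9. Oxidative work-up (H2O2, NaHCO3) frees the C8α,C9α-dihydroxy C6 ketone F8. Acetalisation with cyclohexanecarbaldehyde dimethyl acetal (pyridinium p-toluenesulfonate), followed by DBU equilibration of C5, returns the route at 19.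

Further compounds
F1 | step 19 | C8 tert-butyl malonate of 24, C9 hydroxyl free | C=C[C@]1(C)[C@H](O)[C@H](OC(=O)CC(=O)OC(C)(C)C)C[C@@H](OC(=O)/C(C)=C\C)[C@H]1C(=C)CO[Si](c1ccccc1)(c1ccccc1)C(C)(C)C
F2 | step 19 | C9 acetate of F1 | C=C[C@]1(C)[C@H](OC(C)=O)[C@H](OC(=O)CC(=O)OC(C)(C)C)C[C@@H](OC(=O)/C(C)=C\C)[C@H]1C(=C)CO[Si](c1ccccc1)(c1ccccc1)C(C)(C)C
F3 | step 19 | C8 tert-butyl diazomalonate | C=C[C@]1(C)[C@H](OC(C)=O)[C@H](OC(=O)C(=[N+]=[N-])C(=O)OC(C)(C)C)C[C@@H](OC(=O)/C(C)=C\C)[C@H]1C(=C)CO[Si](c1ccccc1)(c1ccccc1)C(C)(C)C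
F4 | step 19 | trans-fused α-(tert-butoxycarbonyl) γ-lactone | C=C[C@]1(C)[C@H](OC(C)=O)[C@@H]2OC(=O)C(C(=O)OC(C)(C)C)[C@H]2[C@@H](OC(=O)/C(C)=C\C)[C@H]1C(=C)CO[Si](c1ccccc1)(c1ccccc1)C(C)(C)C
F5 | step 19 | trans-fused α-carboxy γ-lactone | C=C[C@]1(C)[C@H](OC(C)=O)[C@@H]2OC(=O)C(C(=O)O)[C@H]2[C@@H](OC(=O)/C(C)=C\C)[C@H]1C(=C)CO[Si](c1ccccc1)(c1ccccc1)C(C)(C)C
F6 | step 11 | tertiary C5 alcohol from 10 and 14 | C=C[C@]1(C)[C@H](O[Si](CC)(CC)CC)C=CC(O[Si](CC)(CC)CC)C1(O)C(=C)CO[Si](c1ccccc1)(c1ccccc1)C(C)(C)C
F7 | step 12 | cyclic O8,O9 phenylboronate ketone | C=C[C@]1(C)[C@@H]2OB(c3ccccc3)O[C@@H]2CC(=O)C1C(=C)CO[Si](c1ccccc1)(c1ccccc1)C(C)(C)C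
F8 | step 12 | C8α,C9α-dihydroxy C6 ketone | C=C[C@]1(C)[C@H](O)[C@H](O)CC(=O)C1C(=C)CO[Si](c1ccccc1)(c1ccccc1)C(C)(C)C
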